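The route rests on disconnecting the C6–C7 bond shared by the ten-membered carbocycle and the α-methylene-γ-butyrolactone. C7 is the β-carbon of the C11(=C13)–C12 acrylate and C6 a carbinol carbon, so the bond is made by reversing the polarity of C7: an allylic bromide is turned by CrCl2 into an allylchromium nucleophile that attacks a C6 (Z)-enal (intramolecular Nozaki–Hiyama–Kishi allylation). One operation closes the carbocycle, sets C6 and C7 and delivers the lactone. The precursor is an acyclic (3S,8S)-configured chain with a (Z)-enal at one end and a 2-(bromomethyl)acrylate at the other; C8 is inverted afterwards when the epoxy acid is attached.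

Key step: step 17

Remark: locants C1–C15 follow germacrane numbering of the target (C6 lactone carbinol, C7 ring-fusion carbon, C12 lactone carbonyl, C13 exocyclic methylene, C14 methyl on C10, C15 methyl on C4). The side-chain acid is taken as drawn, (2R,3S), the epoxide of the (E)-acid. Glycidyl ether 5 and alcohol 30 are assumed to be catalogue compounds.

Step 1
Reactants: 1 but-2-yn-1-ol
Product: 3 (Z)-3-iodobut-2-en-1-ol, via cyclic vinylalanate 2 (not isolated)
Conditions: Red-Al [NaAlH2(OCH2CH2OMe)2], THF, 0 °C to rt; then I2, −78 °C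
Reagents that add atoms: iodine, II
Why: The propargylic alkoxide directs a trans-hydroalumination that places aluminium on C3, and iodinolysis with retention gives the (Z)-iodide with iodine cis to the hydroxymethyl group.

Step 2
Reactants: 3 (Z)-3-iodobut-2-en-1-ol
Product: 4 (Z)-tert-butyl[(3-iodobut-2-en-1-yl)oxy]dimethylsilane
Conditions: TBSCl, imidazole, CH2Cl2, 0 °C to rt
Reagents that add atoms: tert-butyldimethylsilyl chloride, C[Si](C)(Cl)C(C)(C)C
Why: Standard silylation masks O6 through the organometallic steps.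

Step 3
Reactants: 5 (S)-2-{[(4-methoxybenzyl)oxy]methyl}oxirane
Product: 6 (S)-1-[(4-methoxybenzyl)oxy]pent-4-yn-2-ol
Conditions: LiC≡CH·H2NCH2CH2NH2, DMSO, rt
Reagents that add atoms: lithium acetylide–ethylenediamine complex, [Li]C#C.NCCN
Why: SN2 opening at the unsubstituted epoxide carbon leaves the stereocentre (future C8) untouched and brings in C1 and C10 as the alkyne.

Step 4
Reactants: 6 (S)-1-[(4-methoxybenzyl)oxy]pent-4-yn-2-ol
Product: 7 (S)-tert-butyl({1-[(4-methoxybenzyl)oxy]pent-4-yn-2-yl}oxy)dimethylsilane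
Conditions: TBSCl, imidazole, DMF, rt
Reagents that add atoms: tert-butyldimethylsilyl chloride, C[Si](C)(Cl)C(C)(C)C
Why: Silylation of the secondary alcohol; the silyl ether later serves as the Felkin-type control element at C8 in step 17.

Step 5
Reactants: 7 (S)-silyl ether of the pentynol, 8 oxirane
Product: 11 (3E,6S)-6-[(tert-butyldimethylsilyl)oxy]-7-[(4-methoxybenzyl)oxy]-4-methylhept-3-en-1-ol, via alkenylalane 9 (not isolated), via lithium alanate 10 (not isolated)
Conditions: AlMe3, Cp2ZrCl2 (0.25 equiv), CH2Cl2, 0 °C to rt; then n-BuLi, THF, −78 °C; then 8, −78 °C to rt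
Reagents that add atoms: trimethylaluminium, C[Al](C)C
Why: Zirconium-catalysed syn-carboalumination (Negishi) puts methyl on C10 and aluminium on C1 to fix the (E)-trisubstituted alkene, and the derived alanate opens oxirane with retention of geometry to add C2 and C3.

Step 6
Reactants: 11 homoallylic alcohol
Product: 12 (3E,6S)-6-[(tert-butyldimethylsilyl)oxy]-7-[(4-methoxybenzyl)oxy]-4-methylhept-3-enal
Conditions: Dess–Martin periodinane, NaHCO3, CH2Cl2, 0 °C
Reagents that add atoms: none
Why: Buffered Dess–Martin oxidation should give the β,γ-unsaturated aldehyde without migration of the double bond; 12 is used at once.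

Step 7
Reactants: 12 aldehyde, 4 (Z)-vinyl iodide
Product: 14 (2Z,6E,9S)-1,9-bis[(tert-butyldimethylsilyl)oxy]-10-[(4-methoxybenzyl)oxy]-3,7-dimethyldeca-2,6-dien-4-ol (both epimers at the carbinol, C3 of the target), via alkenylchromium 13 (not isolated)
Conditions: CrCl2 (4 equiv), NiCl2 (2 mol %), DMSO, rt
Reagents that add atoms: none
Why: Nozaki–Hiyama–Kishi coupling: nickel-catalysed activation of the alkenyl iodide, transmetalation to trivalent chromium and non-basic addition to the enolisable aldehyde with retention of the (Z)-geometry; C3 is not controlled here and is reset in steps 8 and 9.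

Step 8
Reactants: 14 allylic alcohol (epimers)
Product: 15 (2Z,6E,9S)-1,9-bis[(tert-butyldimethylsilyl)oxy]-10-[(4-methoxybenzyl)oxy]-3,7-dimethyldeca-2,6-dien-4-one
Conditions: Dess–Martin periodinane, NaHCO3, CH2Cl2, 0 °C
Reagents that add atoms: none
Why: Oxidation of the allylic alcohol converges both C3 epimers on one enone.

Step 9
Reactants: 15 enone
Product: 16 (2Z,4S,6E,9S)-1,9-bis[(tert-butyldimethylsilyl)oxy]-10-[(4-methoxybenzyl)oxy]-3,7-dimethyldeca-2,6-dien-4-ol
Conditions: (R)-2-methyl-CBS-oxazaborolidine (0.3 equiv), catecholborane, toluene, −78 °C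
Reagents that add atoms: none
Why: Corey–Bakshi–Shibata reduction: with the α-branched alkenyl group as the large and the C2 methylene as the small substituent, the (R)-catalyst should deliver hydride to give the (S)-carbinol (3β-oxygen of the target).

Step 10
Reactants: 16 (4S)-allylic alcohol
Product: 17 (2Z,4S,6E,9S)-1,9-bis[(tert-butyldimethylsilyl)oxy]-10-[(4-methoxybenzyl)oxy]-3,7-dimethyldeca-2,6-dien-4-yl benzoate
Conditions: BzCl, pyridine, DMAP (cat.), CH2Cl2, 0 °C
Reagents that add atoms: benzoyl chloride, O=C(Cl)c1ccccc1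
Why: Acylation of the allylic alcohol installs the C3 benzoate of the target.

Step 11
Reactants: 17 benzoate
Product: 18 (2Z,4S,6E,9S)-1,9-bis[(tert-butyldimethylsilyl)oxy]-10-hydroxy-3,7-dimethyldeca-2,6-dien-4-yl benzoate
Conditions: DDQ, CH2Cl2–pH 7 buffer, 0 °C
Reagents that add atoms: none
Why: Oxidative cleavage of the 4-methoxybenzyl ether by DDQ leaves silyl ethers, benzoate and alkenes untouched.

Step 12
Reactants: 18 primary alcohol
Product: 19 (2Z,4S,6E,9S)-1,9-bis[(tert-butyldimethylsilyl)oxy]-3,7-dimethyl-10-oxodeca-2,6-dien-4-yl benzoate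
Conditions: Dess–Martin periodinane, NaHCO3, CH2Cl2, 0 °C
Reagents that add atoms: none
Why: Buffered Dess–Martin oxidation should give the α-silyloxy aldehyde (C7) without epimerisation at C8.

Step 13
Reactants: 19 aldehyde, 20 methyl propiolate
Product: 22 methyl (4S,6E,9S,10Z)-9-(benzoyloxy)-4,12-bis[(tert-butyldimethylsilyl)oxy]-3-hydroxy-6,10-dimethyl-2-methylidenedodeca-6,10-dienoate (both epimers at the carbinol, C7 of the target), via α-aluminoacrylate 21 (not isolated)
Conditions: 20, DIBAL-H (i-Bu2AlH), NMO, THF, 0 °C; then 19, 0 °C to rt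
Reagents that add atoms: none
Why: Hydroalumination of the propiolate gives the α-aluminoacrylate, which adds to the aldehyde as a fast equivalent of the Morita–Baylis–Hillman reaction; the C7 carbinol configuration is irrelevant because C7 becomes trigonal in step 14.

Step 14
Reactants: 22 allylic alcohol (epimers)
Product: 23 methyl (2Z,4S,6E,9S,10Z)-9-(benzoyloxy)-2-(bromomethyl)-4,12-bis[(tert-butyldimethylsilyl)oxy]-6,10-dimethyldodeca-2,6,10-trienoate
Conditions: NBS, Me2S, CH2Cl2, −20 °C to 0 °C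
Reagents that add atoms: N-bromosuccinimide, O=C1CCC(=O)N1Br
Why: The alcohol is activated as an alkoxysulfonium salt (Corey–Kim reagent) and bromide attacks the terminal methylene with allylic transposition (SN2'), which should give the conjugated 2-(bromomethyl)enoate with the favoured (Z)-geometry.

Step 15
Reactants: 23 allylic bromide
Product: 24 methyl (2Z,4S,6E,9S,10Z)-9-(benzoyloxy)-2-(bromomethyl)-4-[(tert-butyldimethylsilyl)oxy]-12-hydroxy-6,10-dimethyldodeca-2,6,10-trienoate
Conditions: aq. HF (48 %), MeCN, −10 °C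
Reagents that add atoms: none
Why: Acidic fluoride cleaves the unhindered primary allylic silyl ether much faster than the hindered secondary one at C8 and does not displace the allylic bromide.

Step 16
Reactants: 24 allylic alcohol
Product: 25 methyl (2Z,4S,6E,9S,10Z)-9-(benzoyloxy)-2-(bromomethyl)-4-[(tert-butyldimethylsilyl)oxy]-6,10-dimethyl-12-oxododeca-2,6,10-trienoate
Conditions: MnO2 (activated), CH2Cl2, rt
Reagents that add atoms: none
Why: MnO2 oxidises the allylic alcohol under neutral heterogeneous conditions, which should preserve the (Z)-enal and the allylic bromide.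

Step 17
Reactants: 25 bromo enal
Product: 28 3β-(benzoyloxy)-8α-[(tert-butyldimethylsilyl)oxy]germacra-1(10)E,4Z,11(13)-trien-12,6α-olide (H-6β, H-7α), via allylchromium 26 (not isolated), via chromium alkoxide 27 (not isolated)
Conditions: CrCl2 (10 equiv), THF–DMF, rt, slow addition of 25 to a final concentration of 2 mM; aq. NH4Cl work-up
Reagents that add atoms: none
Why: Two one-electron transfers from divalent chromium convert the allylic bromide into the σ-allylchromium species 26, which makes the normally electrophilic enoate β-carbon C7 a nucleophile that adds to the C6 aldehyde through a chair-like six-membered Zimmerman–Traxler transition state; the closest known reaction type is the intramolecular Nozaki–Hiyama–Kishi (Barbier-type) 2-(alkoxycarbonyl)allylation used for ten-membered carbocycles. The carbocycle closes by a 10-exo-trig 1,2-addition, and the chromium alkoxide 27 then closes the lactone by 5-exo-trig acyl substitution at the methyl ester with loss of methoxide. The anti C6/C7 relationship (trans-fused lactone, H-6β/H-7α) follows from the chair transition state of the allylchromium isomer that carries C8 pseudo-equatorially, the form through which γ-substituted allylchromium reagents react whatever the bromide geometry. The absolute sense at C7 is set by C8: allylic 1,3-strain with the C11 substituent holds H-8 in the plane of the allyl unit, the silyloxy group lies anti to the incoming aldehyde (Felkin-type) and the C9 tether carrying the aldehyde sits on the attacked face, which from the (8S)-ether gives the C6/C7 configuration of the target. The step needs 1,2-addition to the (Z)-enal without Z to E isomerisation, ring closure ahead of intermolecular coupling and retention of the C8 oxygen; the non-basic reagent, high dilution and the poor leaving-group ability of the silyl ether should secure these.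

Step 18
Reactants: 28 silyl ether
Product: 29 3β-(benzoyloxy)-8α-hydroxygermacra-1(10)E,4Z,11(13)-trien-12,6α-olide
Conditions: HF·pyridine, pyridine, THF, 0 °C to rt
Reagents that add atoms: none
Why: Buffered HF·pyridine removes the secondary silyl ether without opening the lactone or isomerising the diene.

Step 19
Reactants: 30 (E)-2-methylbut-2-en-1-ol
Product: 31 [(2S,3S)-2,3-dimethyloxiran-2-yl]methanol
Conditions: Ti(OiPr)4 (cat.), L-(+)-diethyl tartrate, t-BuOOH, 4 Å molecular sieves, CH2Cl2, −20 °C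
Reagents that add atoms: tert-butyl hydroperoxide, CC(C)(C)OO
Why: Sharpless asymmetric epoxidation: with L-(+)-diethyl tartrate the trisubstituted (E)-allylic alcohol is epoxidised on the face that gives the (2S,3S)-epoxy alcohol.

Step 20
Reactants: 31 epoxy alcohol
Product: 32 (2R,3S)-2,3-dimethyloxirane-2-carboxylic acid
Conditions: RuCl3 (cat.), NaIO4, CCl4–MeCN–H2O, rt
Reagents that add atoms: sodium periodate, [Na+].[O-]I(=O)(=O)=O; water, O
Why: RuO4 generated in situ (Sharpless conditions) oxidises the primary alcohol to the acid without touching the epoxide; the descriptor at C2 changes only through the priority rules.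

Step 21
Reactants: 29 8α-alcohol, 32 epoxy acid
Product: 34 3β-(benzoyloxy)-8β-{[(2R,3S)-2,3-dimethyloxirane-2-carbonyl]oxy}germacra-1(10)E,4Z,11(13)-trien-12,6α-olide, via alkoxyphosphonium carboxylate 33 (not isolated)
Conditions: PPh3, DIAD, toluene, 0 °C to rt
Reagents that add atoms: none
Why: Mitsunobu esterification: the C8 oxygen is activated as the alkoxyphosphonium ion and displaced by the carboxylate with SN2 inversion, which should convert the 8α-alcohol into the 8β-ester and attach the side chain in one operation.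

Step 22
Reactants: 34 diene ester
Product: 35 CNP0324463.5, 3β-(benzoyloxy)-1β,10α-epoxy-8β-{[(2R,3S)-2,3-dimethyloxirane-2-carbonyl]oxy}germacra-4Z,11(13)-dien-12,6α-olide
Conditions: mCPBA, NaHCO3, CH2Cl2, 0 °C
Reagents that add atoms: 3-chloroperoxybenzoic acid, O=C(OO)c1cccc(Cl)c1
Why: Prilezhaev epoxidation: C1=C10 is the only electron-rich alkene (C4=C5 carries two allylic acyloxy groups, C11=C13 is conjugated), and attack on its exposed outer face, with the C10 methyl held on the β-face of the ring, should give the 1β,10α-epoxide (1R,10R).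

Compound list

1 | but-2-yn-1-ol | CC#CCO | starting material
2 | sodium 2,2-bis(2-methoxyethoxy)-3-methyl-2,5-dihydro-1,2-oxaaluminol-2-uide (cyclic vinylalanate) | CC1=CCO[Al-]1(OCCOC)OCCOC.[Na+] | intermediate
3 | (Z)-3-iodobut-2-en-1-ol | C/C(I)=C/CO | intermediate
4 | (Z)-tert-butyl[(3-iodobut-2-en-1-yl)oxy]dimethylsilane | C/C(I)=C/CO[Si](C)(C)C(C)(C)C | intermediate
5 | (S)-2-{[(4-methoxybenzyl)oxy]methyl}oxirane | C1O[C@@H]1COCc1ccc(OC)cc1 | starting material
6 | (S)-1-[(4-methoxybenzyl)oxy]pent-4-yn-2-ol | C#CC[C@H](O)COCc1ccc(OC)cc1 | intermediate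
7 | (S)-tert-butyl({1-[(4-methoxybenzyl)oxy]pent-4-yn-2-yl}oxy)dimethylsilane | C#CC[C@H](O[Si](C)(C)C(C)(C)C)COCc1ccc(OC)cc1 | intermediate
8 | oxirane | C1CO1 | starting material
9 | (E)-alkenyl(dimethyl)alane from 7 (Al on C1, cis to the C10 methyl) | C[Al](C)/C=C(\C)C[C@H](O[Si](C)(C)C(C)(C)C)COCc1ccc(OC)cc1 | intermediate
10 | lithium butyl(dimethyl)[(E)-alkenyl]alanate from 9 | [Li+].CCCC[Al-](C)(C)/C=C(\C)C[C@H](O[Si](C)(C)C(C)(C)C)COCc1ccc(OC)cc1 | intermediate
11 | (3E,6S)-6-[(tert-butyldimethylsilyl)oxy]-7-[(4-methoxybenzyl)oxy]-4-methylhept-3-en-1-ol | OCC/C=C(\C)C[C@H](O[Si](C)(C)C(C)(C)C)COCc1ccc(OC)cc1 | intermediate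
12 | (3E,6S)-6-[(tert-butyldimethylsilyl)oxy]-7-[(4-methoxybenzyl)oxy]-4-methylhept-3-enal | O=CC/C=C(\C)C[C@H](O[Si](C)(C)C(C)(C)C)COCc1ccc(OC)cc1 | intermediate
13 | (Z)-[4-(tert-butyldimethylsilyloxy)but-2-en-2-yl]chromium dichloride | C/C([Cr](Cl)Cl)=C/CO[Si](C)(C)C(C)(C)C | intermediate
14 | (2Z,6E,9S)-1,9-bis[(tert-butyldimethylsilyl)oxy]-10-[(4-methoxybenzyl)oxy]-3,7-dimethyldeca-2,6-dien-4-ol, both C4 epimers | C/C(=C/CO[Si](C)(C)C(C)(C)C)C(O)C/C=C(\C)C[C@H](O[Si](C)(C)C(C)(C)C)COCc1ccc(OC)cc1 | intermediate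
15 | (2Z,6E,9S)-1,9-bis[(tert-butyldimethylsilyl)oxy]-10-[(4-methoxybenzyl)oxy]-3,7-dimethyldeca-2,6-dien-4-one | C/C(=C/CO[Si](C)(C)C(C)(C)C)C(=O)C/C=C(\C)C[C@H](O[Si](C)(C)C(C)(C)C)COCc1ccc(OC)cc1 | intermediate
16 | (2Z,4S,6E,9S)-1,9-bis[(tert-butyldimethylsilyl)oxy]-10-[(4-methoxybenzyl)oxy]-3,7-dimethyldeca-2,6-dien-4-ol | C/C(=C/CO[Si](C)(C)C(C)(C)C)[C@@H](O)C/C=C(\C)C[C@H](O[Si](C)(C)C(C)(C)C)COCc1ccc(OC)cc1 | intermediate
17 | (2Z,4S,6E,9S)-1,9-bis[(tert-butyldimethylsilyl)oxy]-10-[(4-methoxybenzyl)oxy]-3,7-dimethyldeca-2,6-dien-4-yl benzoate | C/C(=C/CO[Si](C)(C)C(C)(C)C)[C@@H](OC(=O)c1ccccc1)C/C=C(\C)C[C@H](O[Si](C)(C)C(C)(C)C)COCc1ccc(OC)cc1 | intermediate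
18 | (2Z,4S,6E,9S)-1,9-bis[(tert-butyldimethylsilyl)oxy]-10-hydroxy-3,7-dimethyldeca-2,6-dien-4-yl benzoate | C/C(=C/CO[Si](C)(C)C(C)(C)C)[C@@H](OC(=O)c1ccccc1)C/C=C(\C)C[C@H](O[Si](C)(C)C(C)(C)C)CO | intermediate
19 | (2Z,4S,6E,9S)-1,9-bis[(tert-butyldimethylsilyl)oxy]-3,7-dimethyl-10-oxodeca-2,6-dien-4-yl benzoate | C/C(=C/CO[Si](C)(C)C(C)(C)C)[C@@H](OC(=O)c1ccccc1)C/C=C(\C)C[C@H](O[Si](C)(C)C(C)(C)C)C=O | intermediate
20 | methyl propiolate | C#CC(=O)OC | starting material
21 | methyl 2-(diisobutylalumanyl)acrylate | C=C(C(=O)OC)[Al](CC(C)C)CC(C)C | intermediate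
22 | methyl (4S,6E,9S,10Z)-9-(benzoyloxy)-4,12-bis[(tert-butyldimethylsilyl)oxy]-3-hydroxy-6,10-dimethyl-2-methylidenedodeca-6,10-dienoate, both C3 epimers | C/C(=C/CO[Si](C)(C)C(C)(C)C)[C@@H](OC(=O)c1ccccc1)C/C=C(\C)C[C@H](O[Si](C)(C)C(C)(C)C)C(O)C(=C)C(=O)OC | intermediate
23 | methyl (2Z,4S,6E,9S,10Z)-9-(benzoyloxy)-2-(bromomethyl)-4,12-bis[(tert-butyldimethylsilyl)oxy]-6,10-dimethyldodeca-2,6,10-trienoate | C/C(=C/CO[Si](C)(C)C(C)(C)C)[C@@H](OC(=O)c1ccccc1)C/C=C(\C)C[C@H](O[Si](C)(C)C(C)(C)C)/C=C(\CBr)C(=O)OC | intermediate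
24 | methyl (2Z,4S,6E,9S,10Z)-9-(benzoyloxy)-2-(bromomethyl)-4-[(tert-butyldimethylsilyl)oxy]-12-hydroxy-6,10-dimethyldodeca-2,6,10-trienoate | C/C(=C/CO)[C@@H](OC(=O)c1ccccc1)C/C=C(\C)C[C@H](O[Si](C)(C)C(C)(C)C)/C=C(\CBr)C(=O)OC | intermediate
25 | methyl (2Z,4S,6E,9S,10Z)-9-(benzoyloxy)-2-(bromomethyl)-4-[(tert-butyldimethylsilyl)oxy]-6,10-dimethyl-12-oxododeca-2,6,10-trienoate | C/C(=C/C=O)[C@@H](OC(=O)c1ccccc1)C/C=C(\C)C[C@H](O[Si](C)(C)C(C)(C)C)/C=C(\CBr)C(=O)OC | intermediate
26 | σ-allylchromium dichloride from 25 (Cr on C13; C7=C11 geometry equilibrating) | C/C(=C/C=O)[C@@H](OC(=O)c1ccccc1)C/C=C(\C)C[C@H](O[Si](C)(C)C(C)(C)C)C=C(C[Cr](Cl)Cl)C(=O)OC | intermediate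
27 | chromium alkoxide of the ten-membered hydroxy ester (C6–O–CrCl2; C6–C7 bond formed, lactone still open) | COC(=O)C(=C)[C@H]1[C@H](O[Cr](Cl)Cl)/C=C(/C)[C@@H](OC(=O)c2ccccc2)C/C=C(\C)C[C@@H]1O[Si](C)(C)C(C)(C)C | intermediate
28 | 3β-(benzoyloxy)-8α-[(tert-butyldimethylsilyl)oxy]germacra-1(10)E,4Z,11(13)-trien-12,6α-olide | C=C1C(=O)O[C@@H]2/C=C(/C)[C@@H](OC(=O)c3ccccc3)C/C=C(\C)C[C@H](O[Si](C)(C)C(C)(C)C)[C@@H]12 | intermediate
29 | 3β-(benzoyloxy)-8α-hydroxygermacra-1(10)E,4Z,11(13)-trien-12,6α-olide | C=C1C(=O)O[C@@H]2/C=C(/C)[C@@H](OC(=O)c3ccccc3)C/C=C(\C)C[C@H](O)[C@@H]12 | intermediate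
30 | (E)-2-methylbut-2-en-1-ol | C/C=C(\C)CO | starting material
31 | [(2S,3S)-2,3-dimethyloxiran-2-yl]methanol | OC[C@]1(C)O[C@H]1C | intermediate
32 | (2R,3S)-2,3-dimethyloxirane-2-carboxylic acid | OC(=O)[C@]1(C)O[C@H]1C | intermediate
33 | C8 alkoxytriphenylphosphonium salt of 29 with the carboxylate of 32 | C=C1C(=O)O[C@@H]2/C=C(/C)[C@@H](OC(=O)c3ccccc3)C/C=C(\C)C[C@H](O[P+](c3ccccc3)(c3ccccc3)c3ccccc3)[C@@H]12.[O-]C(=O)[C@]1(C)O[C@H]1C | intermediate
34 | 3β-(benzoyloxy)-8β-{[(2R,3S)-2,3-dimethyloxirane-2-carbonyl]oxy}germacra-1(10)E,4Z,11(13)-trien-12,6α-olide | C=C1C(=O)O[C@@H]2/C=C(/C)[C@@H](OC(=O)c3ccccc3)C/C=C(\C)C[C@@H](OC(=O)[C@]3(C)O[C@H]3C)[C@@H]12 | intermediate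
35 | CNP0324463.5, (1R,3S,6R,7R,8R,10R)-configured 1β,10α-epoxide of 34 | C=C1C(=O)O[C@@H]2/C=C(/C)[C@@H](OC(=O)c3ccccc3)C[C@H]3O[C@]3(C)C[C@@H](OC(=O)[C@]3(C)O[C@H]3C)[C@@H]12 | target

Total step count: 22. Longest linear sequence: 18 steps (steps 3–18, 21 and 22, from glycidyl ether 5).

Steps most likely to fail

Step 17. The face of the allylchromium unit that is attacked may be dictated by strain in the forming ring instead of by the C8 silyloxy centre, and syn addition or intermolecular coupling may compete. The fallback sets out from bromo enal 25 and replaces substrate control by catalyst control: the same closure would be run as a chromium-catalysed asymmetric 2-(alkoxycarbonyl)allylation (catalytic CrCl2, a chiral bis(oxazolinyl)carbazole ligand, Mn powder and Cp2ZrCl2 for turnover), so that the ligand selects the C7 face. It comes back to the route at lactone 28 and makes no new compound.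

Step 21. The activated C8 alcohol may eliminate towards C9, or the homoallylic C1=C10 alkene may take part in the displacement, so that inversion is lost. The fallback sets out from alcohol 29 and inverts C8 by redox instead of substitution. Dess–Martin oxidation would give the 8-ketone F1; Luche reduction (NaBH4, CeCl3·7H2O, MeOH, −78 °C), with hydride approaching the α-face anti to the C7–C11 bond, would give the 8β-alcohol F2. Acid 32 would be activated with 2,4,6-trichlorobenzoyl chloride and Et3N as the mixed anhydride F3 and coupled with F2 and DMAP (Yamaguchi esterification, retention). It comes back at diene ester 34.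

Step 22. The peracid may attack both faces of C1=C10, or the new epoxide may open transannularly under the acidic by-product. The fallback sets out from silyl ether 28 and sets the epoxide under reagent control before the side chain is attached. Shi epoxidation (D-fructose-derived ketone, Oxone, buffered MeCN–dimethoxymethane–water, 0 °C) would give the epoxy silyl ether F4. TBAF buffered with AcOH would give the epoxy alcohol F5. Mitsunobu esterification with 32 (PPh3, DIAD), through the alkoxyphosphonium carboxylate F6, would invert C8 and comes back at target 35.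

Further compounds

F0 | step 17 | none | none
F1 | step 21 | 3β-(benzoyloxy)-8-oxogermacra-1(10)E,4Z,11(13)-trien-12,6α-olide | C=C1C(=O)O[C@@H]2/C=C(/C)[C@@H](OC(=O)c3ccccc3)C/C=C(\C)CC(=O)[C@@H]12
F2 | step 21 | 3β-(benzoyloxy)-8β-hydroxygermacra-1(10)E,4Z,11(13)-trien-12,6α-olide | C=C1C(=O)O[C@@H]2/C=C(/C)[C@@H](OC(=O)c3ccccc3)C/C=C(\C)C[C@@H](O)[C@@H]12
F3 | step 21 | (2R,3S)-2,3-dimethyloxirane-2-carboxylic 2,4,6-trichlorobenzoic anhydride | O=C(OC(=O)c1c(Cl)cc(Cl)cc1Cl)[C@]1(C)O[C@H]1C
F4 | step 22 | 3β-(benzoyloxy)-8α-[(tert-butyldimethylsilyl)oxy]-1β,10α-epoxygermacra-4Z,11(13)-dien-12,6α-olide | C=C1C(=O)O[C@@H]2/C=C(/C)[C@@H](OC(=O)c3ccccc3)C[C@H]3O[C@]3(C)C[C@H](O[Si](C)(C)C(C)(C)C)[C@@H]12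
F5 | step 22 | 3β-(benzoyloxy)-1β,10α-epoxy-8α-hydroxygermacra-4Z,11(13)-dien-12,6α-olide | C=C1C(=O)O[C@@H]2/C=C(/C)[C@@H](OC(=O)c3ccccc3)C[C@H]3O[C@]3(C)C[C@H](O)[C@@H]12
F6 | step 22 | C8 alkoxytriphenylphosphonium salt of F5 with the carboxylate of 32 | C=C1C(=O)O[C@@H]2/C=C(/C)[C@@H](OC(=O)c3ccccc3)C[C@H]3O[C@]3(C)C[C@H](O[P+](c3ccccc3)(c3ccccc3)c3ccccc3)[C@@H]12.[O-]C(=O)[C@]1(C)O[C@H]1C
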